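**Retrosynthetic overview**
1. The target (23) ⇒ global deprotection of 21, which comes from Yamaguchi esterification of silyl-protected hymeglusin acid 18 with the secondary alcohol of the ring-opened half 19.
2. 18 ⇐ (2R,3R)-β-lactone 16 (ester acidolysis); 19 ⇐ (2S,3S)-β-lactone 17 by acyl–oxygen opening with 4-methoxybenzyl alcohol.
3. 16 and 17 ⇐ one aldehyde 12 plus one anhydride 15 (from acid 14), by a trans-selective isothiourea-catalysed formal [2+2] run with the two mirror-image catalysts.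
4. 12 ⇐ alkynol 7 + enol triflate 9 (carboalumination/Negishi coupling); 7 ⇐ enal 5 by organocatalytic transfer hydrogenation (C7, first stereocentre) and alkyne homologation; 5 ⇐ hept-6-yn-1-ol.
5. Rings: the only rings are two oxetan-2-ones, closed in steps 10 and 11; the one from step 11 is reopened in step 13, the one from step 10 is kept to the end.

Assumption: the sense of induction quoted for each chiral catalyst follows the accepted face-shielding model; if an experiment shows the opposite sense, the mirror-image (or pseudo-enantiomeric) catalyst is used with no other change.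

**Step 1**
Reactants: 1 hept-6-yn-1-ol
Product: 4 (E)-3-methyloct-2-ene-1,8-diol, via alkenylalane 2 (not isolated), via lithium alanate 3 (not isolated)
Conditions: Me3Al (3 equiv), Cp2ZrCl2 (25 mol%), CH2Cl2, 0 °C to rt; evaporate; n-BuLi (1 equiv), THF/hexane, −78 °C; (CH2O)n, −78 °C to rt; aq. NH4Cl
Reagents that add atoms: trimethylaluminium C[Al](C)C; formaldehyde (as paraformaldehyde) C=O
Why: Negishi zirconium-catalysed syn-carboalumination of the terminal alkyne (hydroxyl masked in situ as its dimethylaluminium alkoxide) puts Me and Al cis, and the derived alanate adds to formaldehyde with retention, so only the E trisubstituted alkene forms.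

**Step 2**
Reactants: 4 (E)-3-methyloct-2-ene-1,8-diol
Product: 5 (E)-8-hydroxy-3-methyloct-2-enal
Conditions: MnO2 (15 equiv), CH2Cl2, rt
Reagents that add atoms: none
Why: Allylic oxidation with MnO2 converts only the allylic alcohol and leaves the saturated primary alcohol untouched.

**Step 3**
Reactants: 5 (E)-8-hydroxy-3-methyloct-2-enal
Product: 6 (R)-8-hydroxy-3-methyloctanal
Conditions: (R)-2-tert-butyl-3-methylimidazolidin-4-one·Cl3CCO2H (20 mol%), Hantzsch ester [diethyl 2,6-dimethyl-1,4-dihydropyridine-3,5-dicarboxylate] (1.2 equiv), CHCl3, −30 °C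
Reagents that add atoms: none
Why: Imidazolidinone-catalysed iminium transfer hydrogenation, in which the Hantzsch ester delivers hydride to the β-carbon of the (E)-iminium ion on the face away from the tert-butyl group, sets the first stereocentre as R (about 90–95% ee expected for a β-methyl/β-alkyl enal) and tolerates the free hydroxyl.

**Step 4**
Reactants: 6 (R)-8-hydroxy-3-methyloctanal
Product: 7 (R)-6-methylnon-8-yn-1-ol
Conditions: Ohira–Bestmann reagent (1.3 equiv), K2CO3 (2 equiv), MeOH, 0 °C to rt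
Reagents that add atoms: dimethyl (1-diazo-2-oxopropyl)phosphonate CC(=O)C(=[N+]=[N-])P(=O)(OC)OC
Why: Ohira–Bestmann (Seyferth–Gilbert) homologation gives the terminal alkyne under mild K2CO3/MeOH conditions that cannot epimerise the β-stereocentre or affect the free alcohol.

**Step 5**
Reactants: 8 tert-butyl 3-oxobutanoate
Product: 9 tert-butyl (E)-3-{[(trifluoromethyl)sulfonyl]oxy}but-2-enoate
Conditions: Tf2O (1.2 equiv), aq. Me4NOH, hexane, 5 °C
Reagents that add atoms: trifluoromethanesulfonic anhydride O=S(=O)(OS(=O)(=O)C(F)(F)F)C(F)(F)F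
Why: O-triflation of the β-keto ester enolate with a non-chelating tetramethylammonium counter-ion gives the (E)-enol triflate selectively, the geometry that becomes the 2E double bond.

**Step 6**
Reactants: 7 (R)-6-methylnon-8-yn-1-ol; 9 tert-butyl (E)-3-{[(trifluoromethyl)sulfonyl]oxy}but-2-enoate
Product: 11 tert-butyl (2E,4E,7R)-12-hydroxy-3,5,7-trimethyldodeca-2,4-dienoate, via alkenylalane 10 (not isolated)
Conditions: Me3Al (3 equiv), Cp2ZrCl2 (25 mol%), CH2Cl2, 0 °C to rt; evaporate; then 9, Pd(PPh3)4 (5 mol%), ZnCl2 (0.5 equiv), THF, rt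
Reagents that add atoms: trimethylaluminium C[Al](C)C
Why: Negishi syn-carboalumination fixes the 4E trisubstituted alkene, and one-pot palladium/zinc-cocatalysed Negishi cross-coupling of the alkenylalane with enol triflate 9 proceeds with retention on both partners to give the (2E,4E)-dienoate directly.

**Step 7**
Reactants: 11 tert-butyl (2E,4E,7R)-12-hydroxy-3,5,7-trimethyldodeca-2,4-dienoate
Product: 12 tert-butyl (2E,4E,7R)-3,5,7-trimethyl-12-oxododeca-2,4-dienoate
Conditions: TEMPO (10 mol%), PhI(OAc)2 (1.1 equiv), CH2Cl2, rt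
Reagents that add atoms: none
Why: Oxoammonium (TEMPO/PhI(OAc)2) oxidation stops at the aldehyde and does not touch the dienoate or the remote stereocentre.

**Step 8**
Reactants: 13 3-[(tert-butyldiphenylsilyl)oxy]propan-1-ol
Product: 14 3-[(tert-butyldiphenylsilyl)oxy]propanoic acid
Conditions: TEMPO (20 mol%), PhI(OAc)2 (2.2 equiv), MeCN/H2O 1:1, rt
Reagents that add atoms: water O
Why: TEMPO/PhI(OAc)2 oxidation in aqueous acetonitrile takes the primary alcohol through the aldehyde hydrate to the acid without cleaving the robust silyl ether.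

**Step 9**
Reactants: 14 3-[(tert-butyldiphenylsilyl)oxy]propanoic acid (2 equiv)
Product: 15 3-[(tert-butyldiphenylsilyl)oxy]propanoic anhydride
Conditions: N,N'-dicyclohexylcarbodiimide (1 equiv per 2 equiv of 14), CH2Cl2, 0 °C to rt; filter; evaporate
Reagents that add atoms: none
Why: Carbodiimide dehydration, in which the O-acylisourea of one acid molecule is acylated by a second carboxylate, gives the symmetric anhydride and insoluble dicyclohexylurea; the anhydride is made once as a single batch and divided between steps 10 and 11.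

**Step 10**
Reactants: 12 tert-butyl (2E,4E,7R)-3,5,7-trimethyl-12-oxododeca-2,4-dienoate; 15 3-[(tert-butyldiphenylsilyl)oxy]propanoic anhydride
Product: 16 tert-butyl (2E,4E,7R)-11-[(2R,3R)-3-{[(tert-butyldiphenylsilyl)oxy]methyl}-4-oxooxetan-2-yl]-3,5,7-trimethylundeca-2,4-dienoate
Conditions: 15 (1.5 equiv), (2R,3S)-HyperBTM [(2R,3S)-3-isopropyl-2-phenyl-3,4-dihydro-2H-benzo[4,5]thiazolo[3,2-a]pyrimidine] (10 mol%), N,N'-bis[3,5-bis(trifluoromethyl)phenyl]thiourea (20 mol%), iPr2NEt (1.5 equiv), CH2Cl2, −40 to 0 °C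
Reagents that add atoms: none
Why: Proposed new method: a metal-free isothiourea-catalysed formal [2+2] of an unactivated, enolisable aliphatic aldehyde with a C1-ammonium enolate, in which N-acylation of the catalyst by anhydride 15 and deprotonation by the released carboxylate/iPr2NEt give a (Z)-enolate locked by the 1,5-O···S contact, the thiourea activates the aldehyde by double hydrogen bonding so that C–C bond formation goes through an open non-chelated transition state on the enolate face anti to the catalyst phenyl group with the alkyl chain anti to the CH2OSi group (anti-aldolate, C3 = R and C2 = R), and 4-exo-trig lactonisation releases the catalyst; the closest known reactions are the isothiourea-catalysed intermolecular [2+2] of anhydrides with trifluoromethyl ketones, the intramolecular nucleophile-catalysed aldol-lactonisation of aldehyde acids and the cis-selective cinchona alkaloid/LiClO4 acyl halide–aldehyde cyclocondensation, none of which gives trans-lactones from simple aliphatic aldehydes.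

**Step 11**
Reactants: 12 tert-butyl (2E,4E,7R)-3,5,7-trimethyl-12-oxododeca-2,4-dienoate; 15 3-[(tert-butyldiphenylsilyl)oxy]propanoic anhydride
Product: 17 tert-butyl (2E,4E,7R)-11-[(2S,3S)-3-{[(tert-butyldiphenylsilyl)oxy]methyl}-4-oxooxetan-2-yl]-3,5,7-trimethylundeca-2,4-dienoate
Conditions: 15 (1.5 equiv), (2S,3R)-HyperBTM (10 mol%), N,N'-bis[3,5-bis(trifluoromethyl)phenyl]thiourea (20 mol%), iPr2NEt (1.5 equiv), CH2Cl2, −40 to 0 °C
Reagents that add atoms: none
Why: Proposed new method: the same isothiourea/thiourea formal [2+2] as in step 10 (C1-ammonium enolate from anhydride 15 locked by the 1,5-O···S contact, open hydrogen-bonded transition state, 4-exo-trig lactonisation; closest known reactions are the isothiourea [2+2] with trifluoromethyl ketones and the cis-selective cinchona alkaloid/LiClO4 cyclocondensation) run with the mirror-image catalyst, whose phenyl group shields the opposite enolate face so that the trans-lactone forms as (2S,3S), the remote C7 centre exerting no influence.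

**Step 12**
Reactants: 16 tert-butyl (2E,4E,7R)-11-[(2R,3R)-3-{[(tert-butyldiphenylsilyl)oxy]methyl}-4-oxooxetan-2-yl]-3,5,7-trimethylundeca-2,4-dienoate
Product: 18 (2E,4E,7R)-11-[(2R,3R)-3-{[(tert-butyldiphenylsilyl)oxy]methyl}-4-oxooxetan-2-yl]-3,5,7-trimethylundeca-2,4-dienoic acid
Conditions: CF3CO2H/CH2Cl2 1:4, 0 °C to rt
Reagents that add atoms: none
Why: Acidolysis of the tert-butyl ester (loss of the tert-butyl cation as isobutene) frees the dienoic acid, while the tert-butyldiphenylsilyl ether and the β-lactone are stable to anhydrous trifluoroacetic acid.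

**Step 13**
Reactants: 17 tert-butyl (2E,4E,7R)-11-[(2S,3S)-3-{[(tert-butyldiphenylsilyl)oxy]methyl}-4-oxooxetan-2-yl]-3,5,7-trimethylundeca-2,4-dienoate
Product: 19 1-tert-butyl 14-(4-methoxybenzyl) (2E,4E,7R,12S,13S)-13-{[(tert-butyldiphenylsilyl)oxy]methyl}-12-hydroxy-3,5,7-trimethyltetradeca-2,4-dienedioate
Conditions: 4-MeOC6H4CH2OH (3 equiv), La(OtBu)3 (10 mol%), THF, 0 °C to rt
Reagents that add atoms: 4-methoxybenzyl alcohol COc1ccc(CO)cc1
Why: Lanthanum-alkoxide-catalysed alcoholysis cleaves the strained lactone at the acyl–oxygen bond with retention at both centres, giving the anti β-hydroxy ester (12S,13S), while the conjugated tert-butyl ester is far less electrophilic and survives.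

**Step 14**
Reactants: 18 (2E,4E,7R)-11-[(2R,3R)-3-{[(tert-butyldiphenylsilyl)oxy]methyl}-4-oxooxetan-2-yl]-3,5,7-trimethylundeca-2,4-dienoic acid; 19 1-tert-butyl 14-(4-methoxybenzyl) (2E,4E,7R,12S,13S)-13-{[(tert-butyldiphenylsilyl)oxy]methyl}-12-hydroxy-3,5,7-trimethyltetradeca-2,4-dienedioate
Product: 21 1-tert-butyl 14-(4-methoxybenzyl) (2E,4E,7R,12S,13S)-13-{[(tert-butyldiphenylsilyl)oxy]methyl}-12-{[(2E,4E,7R)-11-[(2R,3R)-3-{[(tert-butyldiphenylsilyl)oxy]methyl}-4-oxooxetan-2-yl]-3,5,7-trimethylundeca-2,4-dienoyl]oxy}-3,5,7-trimethyltetradeca-2,4-dienedioate, via mixed trichlorobenzoic anhydride 20 (not isolated)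
Conditions: 2,4,6-Cl3C6H2COCl (1.2 equiv), Et3N (1.5 equiv), toluene, rt; then 19 (1.0 equiv), DMAP (1.5 equiv), toluene, 0 °C to rt
Reagents that add atoms: none
Why: Yamaguchi esterification, in which DMAP attacks mixed anhydride 20 at the less hindered dienoyl carbonyl and transfers the acyl group to the secondary alcohol with retention at C12, under conditions that β-lactones and silyl ethers tolerate.

**Step 15**
Reactants: 21 the fully protected dimer from step 14
Product: 23 target, via bis-silyl diacid 22 (not isolated)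
Conditions: CF3CO2H/CH2Cl2 1:3, anisole (5 equiv), 0 °C to rt; evaporate; HF·pyridine, THF/pyridine, 0 °C to rt
Reagents that add atoms: none
Why: Acidolysis removes the tert-butyl and 4-methoxybenzyl esters (anisole traps the benzyl cation) and fluoride-mediated desilylation then frees both primary alcohols, neither stage affecting the β-lactone, the secondary dienoate ester, the dienes or any stereocentre.

**Compound list**
1 | hept-6-yn-1-ol | OCCCCCC#C | starting material
2 | alkenylalane: [(E)-7-(dimethylalumanyloxy)-2-methylhept-1-en-1-yl]dimethylalumane | C[Al](C)/C=C(\C)CCCCCO[Al](C)C | intermediate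
3 | lithium alanate: lithium butyl[(E)-7-(dimethylalumanyloxy)-2-methylhept-1-en-1-yl]dimethylaluminate | [Li+].CCCC[Al-](C)(C)/C=C(\C)CCCCCO[Al](C)C | intermediate
4 | (E)-3-methyloct-2-ene-1,8-diol | OC/C=C(\C)CCCCCO | intermediate
5 | (E)-8-hydroxy-3-methyloct-2-enal | O=C/C=C(\C)CCCCCO | intermediate
6 | (R)-8-hydroxy-3-methyloctanal | O=CC[C@H](C)CCCCCO | intermediate
7 | (R)-6-methylnon-8-yn-1-ol | C#CC[C@H](C)CCCCCO | intermediate
8 | tert-butyl 3-oxobutanoate | CC(=O)CC(=O)OC(C)(C)C | starting material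
9 | tert-butyl (E)-3-{[(trifluoromethyl)sulfonyl]oxy}but-2-enoate | C/C(OS(=O)(=O)C(F)(F)F)=C\C(=O)OC(C)(C)C | intermediate
10 | alkenylalane: [(1E,4R)-9-(dimethylalumanyloxy)-2,4-dimethylnon-1-en-1-yl]dimethylalumane | C[Al](C)/C=C(\C)C[C@H](C)CCCCCO[Al](C)C | intermediate
11 | tert-butyl (2E,4E,7R)-12-hydroxy-3,5,7-trimethyldodeca-2,4-dienoate | CC(=C\C(=O)OC(C)(C)C)/C=C(\C)C[C@H](C)CCCCCO | intermediate
12 | tert-butyl (2E,4E,7R)-3,5,7-trimethyl-12-oxododeca-2,4-dienoate | CC(=C\C(=O)OC(C)(C)C)/C=C(\C)C[C@H](C)CCCCC=O | intermediate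
13 | 3-[(tert-butyldiphenylsilyl)oxy]propan-1-ol | OCCCO[Si](c1ccccc1)(c1ccccc1)C(C)(C)C | starting material
14 | 3-[(tert-butyldiphenylsilyl)oxy]propanoic acid | OC(=O)CCO[Si](c1ccccc1)(c1ccccc1)C(C)(C)C | intermediate
15 | 3-[(tert-butyldiphenylsilyl)oxy]propanoic anhydride (symmetric anhydride of 14) | O=C(CCO[Si](c1ccccc1)(c1ccccc1)C(C)(C)C)OC(=O)CCO[Si](c1ccccc1)(c1ccccc1)C(C)(C)C | intermediate
16 | tert-butyl (2E,4E,7R)-11-[(2R,3R)-3-{[(tert-butyldiphenylsilyl)oxy]methyl}-4-oxooxetan-2-yl]-3,5,7-trimethylundeca-2,4-dienoate (trans-lactone) | CC(=C\C(=O)OC(C)(C)C)/C=C(\C)C[C@H](C)CCCC[C@H]1OC(=O)[C@@H]1CO[Si](c1ccccc1)(c1ccccc1)C(C)(C)C | intermediate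
17 | tert-butyl (2E,4E,7R)-11-[(2S,3S)-3-{[(tert-butyldiphenylsilyl)oxy]methyl}-4-oxooxetan-2-yl]-3,5,7-trimethylundeca-2,4-dienoate (trans-lactone) | CC(=C\C(=O)OC(C)(C)C)/C=C(\C)C[C@H](C)CCCC[C@@H]1OC(=O)[C@H]1CO[Si](c1ccccc1)(c1ccccc1)C(C)(C)C | intermediate
18 | (2E,4E,7R)-11-[(2R,3R)-3-{[(tert-butyldiphenylsilyl)oxy]methyl}-4-oxooxetan-2-yl]-3,5,7-trimethylundeca-2,4-dienoic acid (O-silyl hymeglusin) | CC(=C\C(=O)O)/C=C(\C)C[C@H](C)CCCC[C@H]1OC(=O)[C@@H]1CO[Si](c1ccccc1)(c1ccccc1)C(C)(C)C | intermediate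
19 | 1-tert-butyl 14-(4-methoxybenzyl) (2E,4E,7R,12S,13S)-13-{[(tert-butyldiphenylsilyl)oxy]methyl}-12-hydroxy-3,5,7-trimethyltetradeca-2,4-dienedioate | CC(=C\C(=O)OC(C)(C)C)/C=C(\C)C[C@H](C)CCCC[C@H](O)[C@H](CO[Si](c1ccccc1)(c1ccccc1)C(C)(C)C)C(=O)OCc1ccc(OC)cc1 | intermediate
20 | mixed trichlorobenzoic anhydride of acid 18 | O=C(OC(=O)c1c(Cl)cc(Cl)cc1Cl)/C=C(C)/C=C(\C)C[C@H](C)CCCC[C@H]1OC(=O)[C@@H]1CO[Si](c1ccccc1)(c1ccccc1)C(C)(C)C | intermediate
21 | fully protected dimer: 19 acylated at O12 by the acyl group of 18 | CC(=C\C(=O)OC(C)(C)C)/C=C(\C)C[C@H](C)CCCC[C@H](OC(=O)/C=C(C)/C=C(\C)C[C@H](C)CCCC[C@H]1OC(=O)[C@@H]1CO[Si](c1ccccc1)(c1ccccc1)C(C)(C)C)[C@H](CO[Si](c1ccccc1)(c1ccccc1)C(C)(C)C)C(=O)OCc1ccc(OC)cc1 | intermediate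
22 | bis-silyl diacid: bis(tert-butyldiphenylsilyl) ether of the target | CC(=C\C(=O)O)/C=C(\C)C[C@H](C)CCCC[C@H](OC(=O)/C=C(C)/C=C(\C)C[C@H](C)CCCC[C@H]1OC(=O)[C@@H]1CO[Si](c1ccccc1)(c1ccccc1)C(C)(C)C)[C@H](CO[Si](c1ccccc1)(c1ccccc1)C(C)(C)C)C(=O)O | intermediate
23 | (2E,4E,7R,12S,13S)-13-(hydroxymethyl)-12-{[(2E,4E,7R)-11-[(2R,3R)-3-(hydroxymethyl)-4-oxooxetan-2-yl]-3,5,7-trimethylundeca-2,4-dienoyl]oxy}-3,5,7-trimethyltetradeca-2,4-dienedioic acid | CC(=C\C(=O)O)/C=C(\C)C[C@H](C)CCCC[C@H](OC(=O)/C=C(C)/C=C(\C)C[C@H](C)CCCC[C@H]1OC(=O)[C@@H]1CO)[C@H](CO)C(=O)O | target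

**Step count**
Total: 15 steps. Longest linear sequence: 10 steps (1, 2, 3, 4, 6, 7, 10, 12, 14, 15).

**Three steps most likely to fail, with fallbacks**

Step 10 (proposed new [2+2], lactone 16). The aldehyde may be too unreactive without a metal, the β-silyloxy enolate may eliminate, or the diastereoselectivity may be poor. The fallback uses known chemistry, sets out from 12, replaces steps 10 and 12, and comes back at 18. Cinchona-alkaloid acyl halide–aldehyde cyclocondensation of 12 with acetyl chloride (O-trimethylsilylquinidine 10 mol%, LiClO4, iPr2NEt, CH2Cl2/Et2O, −78 °C) gives tert-butyl (2E,4E,7R)-3,5,7-trimethyl-11-[(2R)-4-oxooxetan-2-yl]undeca-2,4-dienoate F1. CF3CO2H/CH2Cl2 then frees (2E,4E,7R)-3,5,7-trimethyl-11-[(2R)-4-oxooxetan-2-yl]undeca-2,4-dienoic acid F2. Treatment with LiN(iPr)2 (2.1 equiv, THF, −78 °C) and gaseous CH2O follows; the first equivalent forms the lithium carboxylate, whose γ-protons should be removed only on warming, so the second enolises the lactone. The lactone enolate is hydroxymethylated anti to the ring substituent, giving hymeglusin F3. Silylation with tBuPh2SiCl (2.2 equiv)/imidazole gives tert-butyldiphenylsilyl (2E,4E,7R)-11-[(2R,3R)-3-{[(tert-butyldiphenylsilyl)oxy]methyl}-4-oxooxetan-2-yl]-3,5,7-trimethylundeca-2,4-dienoate F4, whose silyl ester is hydrolysed in the aqueous AcOH work-up to give 18.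

Step 11 (the same new reaction with the mirror-image catalyst, lactone 17). The fallback uses known chemistry, sets out from 12 and 14, replaces steps 11, 13 and 14, and comes back at 21. Acid 14 with (COCl)2/cat. DMF gives 3-[(tert-butyldiphenylsilyl)oxy]propanoyl chloride F5. The known cis-selective cinchona cyclocondensation with 12 (O-trimethylsilylquinidine, LiI, iPr2NEt, CH2Cl2/Et2O, −78 °C) gives tert-butyl (2E,4E,7R)-11-[(2R,3S)-3-{[(tert-butyldiphenylsilyl)oxy]methyl}-4-oxooxetan-2-yl]-3,5,7-trimethylundeca-2,4-dienoate F6. La(OtBu)3/4-methoxybenzyl alcohol opens it with retention to the syn alcohol 1-tert-butyl 14-(4-methoxybenzyl) (2E,4E,7R,12R,13S)-13-{[(tert-butyldiphenylsilyl)oxy]methyl}-12-hydroxy-3,5,7-trimethyltetradeca-2,4-dienedioate F7. Mitsunobu esterification of F7 with acid 18 (PPh3, diisopropyl azodicarboxylate, toluene, 0 °C) inverts C12 to S and gives 21. Dehydration of the β-hydroxy ester is the known competing pathway, held back by the low temperature and the non-polar solvent.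

Step 14 (Yamaguchi esterification). The hindered β-hydroxy ester may react slowly, the activated 3-methyl-dienoic acid may isomerise, or the β-acyloxy ester may eliminate. The fallback replaces DMAP acyl transfer by alkoxide acylation; it sets out from 17 and 18, replaces steps 13 and 14, and comes back at 21. Acid 18 with 1-chloro-N,N,2-trimethylprop-1-en-1-amine (neutral, CH2Cl2, 0 °C) gives (2E,4E,7R)-11-[(2R,3R)-3-{[(tert-butyldiphenylsilyl)oxy]methyl}-4-oxooxetan-2-yl]-3,5,7-trimethylundeca-2,4-dienoyl chloride F8. Separately, lactone 17 is opened at −78 °C in THF with LiOCH2C6H4OMe-4 to the lithium alkoxide of 19 F9. This alkoxide is acylated in the same flask by F8 at −78 °C to give 21.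

**Further compounds**
F1 | step 10 | tert-butyl (2E,4E,7R)-3,5,7-trimethyl-11-[(2R)-4-oxooxetan-2-yl]undeca-2,4-dienoate | CC(=C\C(=O)OC(C)(C)C)/C=C(\C)C[C@H](C)CCCC[C@@H]1CC(=O)O1
F2 | step 10 | (2E,4E,7R)-3,5,7-trimethyl-11-[(2R)-4-oxooxetan-2-yl]undeca-2,4-dienoic acid | CC(=C\C(=O)O)/C=C(\C)C[C@H](C)CCCC[C@@H]1CC(=O)O1
F3 | step 10 | hymeglusin, (2E,4E,7R)-11-[(2R,3R)-3-(hydroxymethyl)-4-oxooxetan-2-yl]-3,5,7-trimethylundeca-2,4-dienoic acid | CC(=C\C(=O)O)/C=C(\C)C[C@H](C)CCCC[C@H]1OC(=O)[C@@H]1CO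
F4 | step 10 | tert-butyldiphenylsilyl (2E,4E,7R)-11-[(2R,3R)-3-{[(tert-butyldiphenylsilyl)oxy]methyl}-4-oxooxetan-2-yl]-3,5,7-trimethylundeca-2,4-dienoate | CC(=C\C(=O)O[Si](c1ccccc1)(c1ccccc1)C(C)(C)C)/C=C(\C)C[C@H](C)CCCC[C@H]1OC(=O)[C@@H]1CO[Si](c1ccccc1)(c1ccccc1)C(C)(C)C
F5 | step 11 | 3-[(tert-butyldiphenylsilyl)oxy]propanoyl chloride | O=C(Cl)CCO[Si](c1ccccc1)(c1ccccc1)C(C)(C)C
F6 | step 11 | tert-butyl (2E,4E,7R)-11-[(2R,3S)-3-{[(tert-butyldiphenylsilyl)oxy]methyl}-4-oxooxetan-2-yl]-3,5,7-trimethylundeca-2,4-dienoate (cis-lactone) | CC(=C\C(=O)OC(C)(C)C)/C=C(\C)C[C@H](C)CCCC[C@H]1OC(=O)[C@H]1CO[Si](c1ccccc1)(c1ccccc1)C(C)(C)C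
F7 | step 11 | 1-tert-butyl 14-(4-methoxybenzyl) (2E,4E,7R,12R,13S)-13-{[(tert-butyldiphenylsilyl)oxy]methyl}-12-hydroxy-3,5,7-trimethyltetradeca-2,4-dienedioate | CC(=C\C(=O)OC(C)(C)C)/C=C(\C)C[C@H](C)CCCC[C@@H](O)[C@H](CO[Si](c1ccccc1)(c1ccccc1)C(C)(C)C)C(=O)OCc1ccc(OC)cc1
F8 | step 14 | (2E,4E,7R)-11-[(2R,3R)-3-{[(tert-butyldiphenylsilyl)oxy]methyl}-4-oxooxetan-2-yl]-3,5,7-trimethylundeca-2,4-dienoyl chloride | O=C(Cl)/C=C(C)/C=C(\C)C[C@H](C)CCCC[C@H]1OC(=O)[C@@H]1CO[Si](c1ccccc1)(c1ccccc1)C(C)(C)C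
F9 | step 14 | lithium alkoxide of 19 | CC(=C\C(=O)OC(C)(C)C)/C=C(\C)C[C@H](C)CCCC[C@H]([O-])[C@H](CO[Si](c1ccccc1)(c1ccccc1)C(C)(C)C)C(=O)OCc1ccc(OC)cc1.[Li+]
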